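**Plan**
1. Retrosynthesis: remove the 4'-O-acetyl mask, cut the acyl–aryl bond C4–C4a of ring C (intramolecular Friedel–Crafts acylation), cut the aryl ether bond O1–C2 (Mitsunobu), and trace the carbinol back to a β-keto ester made from vanillic acid and a malonic half-ester.
2. Forward: the ring B aroyl unit is extended by C3 and C4, ring A (3,4,5-trimethoxyphenol) is joined through O1–C2, and ring C is closed last through C4–C4a in the same flask that unmasks the acid.
3. Enabling feature: the ring A precursor is a 3,4,5-trimethoxyphenoxy group whose only two free carbons (future C4a and C8) are homotopic, each ortho to O1 and to one OMe and para to another, so the tethered acyl carbon C4 can close ring C in only one way and does so under mild acid.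
4. Helper: the 4'-acetate withholds para-oxygen stabilisation from a cation at C2, so the benzylic ether should survive the Mitsunobu step and the acid; it is removed last under neutral conditions.
5. Stereochemistry: C2 is set as the (R)-carbinol by RuCl(p-cymene)[(R,R)-TsDPEN]-catalysed transfer hydrogenation, inverted to (S) in the Mitsunobu step, and then only carried along.

Key step: step 5

Remark: the target is the (2S)-flavanone; the priority order at C2 (O > aryl > CH2 > H) is the same in the carbinol, the open-chain ether and the flavanone, so R → S tracks the inversion directly.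

**Step 1**
Reactants: 1 vanillic acid (4-hydroxy-3-methoxybenzoic acid)
Product: 2 4-acetoxy-3-methoxybenzoic acid
Conditions: Ac2O, aq. NaOH, 0 °C; then HCl to pH 2
Reagents that add atoms: acetic anhydride, CC(=O)OC(C)=O
Why: Schotten–Baumann-type O-acetylation of the phenoxide in cold aqueous alkali should leave the carboxylate free and installs the electron-withdrawing mask of the 4'-oxygen.

**Step 2**
Reactants: 2 4-acetoxy-3-methoxybenzoic acid; 3 mono-tert-butyl malonate (3-tert-butoxy-3-oxopropanoic acid)
Product: 6 tert-butyl 3-(4-acetoxy-3-methoxyphenyl)-3-oxopropanoate, via acid chloride 4 (not isolated), via acylmalonic half-ester 5 (not isolated)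
Conditions: (COCl)2, cat. DMF, CH2Cl2, 0 °C to rt, evaporate; then 3, MgCl2, Et3N, MeCN, 0 °C to rt; cold 1 M HCl
Reagents that add atoms: oxalyl chloride, O=C(Cl)C(=O)Cl (chlorine of the non-isolated acid chloride 4 only)
Why: C-acylation of the magnesium enolate of a malonic half-ester by an aroyl chloride, followed by decarboxylation on acidification (a Claisen-type β-keto ester synthesis), should proceed under a mild amine base that spares the aryl acetate.

**Step 3**
Reactants: 6 tert-butyl 3-(4-acetoxy-3-methoxyphenyl)-3-oxopropanoate
Product: 7 tert-butyl (3R)-3-(4-acetoxy-3-methoxyphenyl)-3-hydroxypropanoate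
Conditions: RuCl(p-cymene)[(R,R)-TsDPEN] (1 mol %), HCO2H/Et3N (5:2), EtOAc, 30 °C
Reagents that add atoms: none
Why: Noyori asymmetric transfer hydrogenation of an aryl ketone, in which the CH/π contact between the η6-arene of the catalyst and the substrate aryl ring orients the ketone as it does acetophenone, so the (R,R)-catalyst should deliver hydride to the Si face and set the (R)-carbinol.

**Step 4**
Reactants: 7 tert-butyl (3R)-3-(4-acetoxy-3-methoxyphenyl)-3-hydroxypropanoate; 8 3,4,5-trimethoxyphenol
Product: 9 tert-butyl (3S)-3-(4-acetoxy-3-methoxyphenyl)-3-(3,4,5-trimethoxyphenoxy)propanoate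
Conditions: PPh3, DIAD, toluene, 0 °C to rt
Reagents that add atoms: none
Why: Mitsunobu etherification, in which the phenol (pKa about 10) displaces the alkoxyphosphonium group by SN2 with inversion and so turns the (R)-carbinol into the (S)-aryl ether, the 4-acetoxy group disfavouring ionisation and the tert-butyl ester lowering the α-acidity that leads to elimination.

**Step 5**
Reactants: 9 tert-butyl (3S)-3-(4-acetoxy-3-methoxyphenyl)-3-(3,4,5-trimethoxyphenoxy)propanoate
Product: 12 (2S)-2-(4-acetoxy-3-methoxyphenyl)-5,6,7-trimethoxychroman-4-one, via carboxylic acid 10 (not isolated), via mixed trifluoroacetic anhydride 11 (not isolated)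
Conditions: TFA/CH2Cl2 (1:3), 0 °C to rt; then TFAA (3 equiv), 0 °C; cold aq. NaHCO3
Reagents that add atoms: trifluoroacetic anhydride, O=C(OC(=O)C(F)(F)F)C(F)(F)F (trifluoroacetyl group of the non-isolated mixed anhydride 11 only)
Why: TFA first cleaves the tert-butyl ester by alkyl–oxygen fission to acid 10, TFAA then turns 10 into the mixed anhydride 11, and the acyl carbon of 11 (or the acylium ion formed from it) is attacked by the ring A carbon ortho to O1, after which loss of a proton restores the arene and leaves the C4 ketone. The closest known reaction type is the intramolecular Friedel–Crafts acylation of 3-aryloxypropanoic acids through their mixed trifluoroacetic anhydrides, the standard chroman-4-one closure. Ring C, the only ring formed, closes in the 6-exo-trig mode at the acyl carbon. No new stereocentre arises; C2 is a spectator and should keep the (S)-configuration set in step 4 because neither the C2–O1 nor the C2–aryl bond is broken. Regioselectivity is not at stake, since the two free carbons of the 3,4,5-trimethoxyphenoxy ring are homotopic and each is activated by O1 and one OMe in ortho and by another OMe in para position, which should let the acylation run at 0 °C without a metal Lewis acid. The chemoselectivity needed, ring closure instead of ionisation of the benzylic C2–O1 bond or acid-catalysed loss of the phenol, is secured by the 4'-acetoxy group, which withholds the para oxygen lone pair from a developing cation at C2, and by the electron-poor β-acyl group; the new ketone in turn deactivates ring A against a second acylation.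

**Step 6**
Reactants: 12 (2S)-2-(4-acetoxy-3-methoxyphenyl)-5,6,7-trimethoxychroman-4-one
Product: 13 agecorynin E, (2S)-2-(4-hydroxy-3-methoxyphenyl)-5,6,7-trimethoxychroman-4-one
Conditions: Candida antarctica lipase B (immobilised), n-BuOH, THF, 40 °C
Reagents that add atoms: none
Why: Lipase-catalysed alcoholysis of a phenolic acetate, a transesterification with precedent on flavonoid acetates, should remove the acetyl group under neutral, base-free conditions, so the retro-oxa-Michael ring opening that racemises flavanones is not triggered.

**Compound list**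
1 | vanillic acid (4-hydroxy-3-methoxybenzoic acid) | COc1cc(C(=O)O)ccc1O | starting material
2 | 4-acetoxy-3-methoxybenzoic acid | CC(=O)Oc1ccc(C(=O)O)cc1OC | intermediate
3 | mono-tert-butyl malonate (3-tert-butoxy-3-oxopropanoic acid) | CC(C)(C)OC(=O)CC(=O)O | starting material
4 | 4-acetoxy-3-methoxybenzoyl chloride | CC(=O)Oc1ccc(C(=O)Cl)cc1OC | intermediate
5 | 2-(4-acetoxy-3-methoxybenzoyl)malonic acid mono-tert-butyl ester (present as its magnesium salt) | CC(=O)Oc1ccc(C(=O)C(C(=O)O)C(=O)OC(C)(C)C)cc1OC | intermediate
6 | tert-butyl 3-(4-acetoxy-3-methoxyphenyl)-3-oxopropanoate | CC(=O)Oc1ccc(C(=O)CC(=O)OC(C)(C)C)cc1OC | intermediate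
7 | tert-butyl (3R)-3-(4-acetoxy-3-methoxyphenyl)-3-hydroxypropanoate | CC(=O)Oc1ccc([C@H](O)CC(=O)OC(C)(C)C)cc1OC | intermediate
8 | 3,4,5-trimethoxyphenol | COc1cc(O)cc(OC)c1OC | starting material
9 | tert-butyl (3S)-3-(4-acetoxy-3-methoxyphenyl)-3-(3,4,5-trimethoxyphenoxy)propanoate | CC(=O)Oc1ccc([C@@H](Oc2cc(OC)c(OC)c(OC)c2)CC(=O)OC(C)(C)C)cc1OC | intermediate
10 | (3S)-3-(4-acetoxy-3-methoxyphenyl)-3-(3,4,5-trimethoxyphenoxy)propanoic acid | CC(=O)Oc1ccc([C@@H](Oc2cc(OC)c(OC)c(OC)c2)CC(=O)O)cc1OC | intermediate
11 | (3S)-3-(4-acetoxy-3-methoxyphenyl)-3-(3,4,5-trimethoxyphenoxy)propanoic trifluoroacetic anhydride | CC(=O)Oc1ccc([C@@H](Oc2cc(OC)c(OC)c(OC)c2)CC(=O)OC(=O)C(F)(F)F)cc1OC | intermediate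
12 | (2S)-2-(4-acetoxy-3-methoxyphenyl)-5,6,7-trimethoxychroman-4-one | CC(=O)Oc1ccc([C@@H]2CC(=O)c3c(cc(OC)c(OC)c3OC)O2)cc1OC | intermediate
13 | agecorynin E, (2S)-2-(4-hydroxy-3-methoxyphenyl)-5,6,7-trimethoxychroman-4-one | COc1cc([C@@H]2CC(=O)c3c(cc(OC)c(OC)c3OC)O2)ccc1O | target

**Totals**
Total step count: 6. Longest linear sequence: 6 steps (1 → 2 → 6 → 7 → 9 → 12 → 13).

**Steps most likely to fail**

Step 5. In TFA the benzylic C2–O1 bond may ionise, or the phenol may be lost by acid-catalysed retro-oxa-Michael reaction, in competition with the acylation. This would erode the enantiomeric purity and divert material to C-alkylated products. The fallback closes the C4–C4a bond before any stereocentre exists and sets C2 afterwards by catalytic asymmetric conjugate arylation. It sets out from 8. Conjugate addition of 8 to ethyl propiolate (DABCO, CH2Cl2, rt) should give ethyl (E)-3-(3,4,5-trimethoxyphenoxy)acrylate F1. Saponification (LiOH, THF/H2O) should give (E)-3-(3,4,5-trimethoxyphenoxy)acrylic acid F2. Cyclodehydration in P2O5/MeSO3H at 60 °C, a Friedel–Crafts closure at either homotopic ortho carbon, should give 5,6,7-trimethoxy-4H-chromen-4-one F3. The 1,4-addition of (4-benzyloxy-3-methoxyphenyl)boronic acid catalysed by Pd(OCOCF3)2 and (R)-t-BuPyOx (NH4PF6, H2O, 1,2-dichloroethane, 60 °C) should give (2S)-2-(4-benzyloxy-3-methoxyphenyl)-5,6,7-trimethoxychroman-4-one F4. The (R)-ligand is the enantiomer expected, from the facial model for cyclic enones, to give the (S)-product; this should be confirmed on the first run. Hydrogenolysis (H2, Pd/C, EtOAc, rt) brings the sequence back to the route at 13.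

Step 4. The activated β-hydroxy ester may eliminate to the cinnamate, partial ionisation may leave the inversion incomplete, and the acetyl group may be transferred to the phenoxide. The fallback forms the ether at the aryl carbon instead of the stereogenic carbon, with retention. It sets out from 6. The transfer hydrogenation of step 3 run with RuCl(p-cymene)[(S,S)-TsDPEN] should give the enantiomeric carbinol tert-butyl (3S)-3-(4-acetoxy-3-methoxyphenyl)-3-hydroxypropanoate F5. Chan–Lam-type O-arylation of F5 with potassium (3,4,5-trimethoxyphenyl)trifluoroborate (Cu(OAc)2·H2O, DMAP, 4 Å molecular sieves, O2, CH2Cl2, rt) leaves the C–O bond at the stereocentre untouched. The (S)-descriptor is therefore kept and the sequence comes back to the route at 9.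

Step 2. The phenolic acetyl group may be transferred to the malonate enolate or to amine-derived nucleophiles, and the enolate may be acylated twice. The fallback replaces the malonate by Meldrum's acid and makes the ester by thermal alcoholysis. It sets out from 4, generated from 2 as in step 2. Acylation of Meldrum's acid (pyridine, CH2Cl2, 0 °C) should give 5-[(4-acetoxy-3-methoxyphenyl)(hydroxy)methylidene]-2,2-dimethyl-1,3-dioxane-4,6-dione F6. Heating F6 with t-BuOH in toluene at 80 °C should open it with loss of acetone and carbon dioxide, and the sequence comes back to the route at 6.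

**Further compounds**
F1 | step 5 | ethyl (E)-3-(3,4,5-trimethoxyphenoxy)acrylate | CCOC(=O)/C=C/Oc1cc(OC)c(OC)c(OC)c1
F2 | step 5 | (E)-3-(3,4,5-trimethoxyphenoxy)acrylic acid | OC(=O)/C=C/Oc1cc(OC)c(OC)c(OC)c1
F3 | step 5 | 5,6,7-trimethoxy-4H-chromen-4-one | O=c1ccoc2cc(OC)c(OC)c(OC)c12
F4 | step 5 | (2S)-2-(4-benzyloxy-3-methoxyphenyl)-5,6,7-trimethoxychroman-4-one | COc1cc([C@@H]2CC(=O)c3c(cc(OC)c(OC)c3OC)O2)ccc1OCc1ccccc1
F5 | step 4 | tert-butyl (3S)-3-(4-acetoxy-3-methoxyphenyl)-3-hydroxypropanoate | CC(=O)Oc1ccc([C@@H](O)CC(=O)OC(C)(C)C)cc1OC
F6 | step 2 | 5-[(4-acetoxy-3-methoxyphenyl)(hydroxy)methylidene]-2,2-dimethyl-1,3-dioxane-4,6-dione | CC(=O)Oc1ccc(C(O)=C2C(=O)OC(C)(C)OC2=O)cc1OC
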